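Positions follow benzofuranone numbering (O1, C2, C3, C3a, C4 to C7, C7a; primes for the second half). Retrosynthetic cuts, in order: the two protecting O6-benzyl groups, both C2–C3 bonds, both C3a–CHO bonds, both C7a–O bonds (each traced back to a C7a–CHO group), and last the C7–C7' biaryl bond.
Enabling feature: in each furanone ring, C2 carries O1, OH and CH3 beside the C3 ketone. It is the arrested tetrahedral intermediate of an acetyl transfer from the phenol oxygen O1 to an acyl anion at C3, so the ring O1–C2–C3–C3a–C7a is a constitutional isomer of an O-acetylsalicylaldehyde unit.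
Forward order: both benzene rings come with 3-hydroxy-4,5-dimethoxybenzaldehyde. Ullmann coupling joins them; Baeyer–Villiger oxidation, ortho-formylation and acetylation dress each ring. The two furanone rings close last, one after the other in one flask, by a carbene-catalysed isomerisation that sets nothing free.
Stereochemistry: C2 and C2' (both R) are set during ring closure by a chiral triazolylidene catalyst, and only a neutral hydrogenolysis follows. The racemic C7–C7' axis is resolved at the same stage, since the two (2R,2'R) atropisomers are diastereomers.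

Key step: step 7

Assumption: the SMILES fixes only C2 and C2' (both R); the hindered C7–C7' axis, which a SMILES string does not encode, is taken as configurationally stable but unassigned, so either (2R,2'R) atropisomer answers the given structure and the one that matches the natural sample is carried through step 8.

Step 1
Reactants: 1 3-hydroxy-4,5-dimethoxybenzaldehyde
Product: 2 2-bromo-3-hydroxy-4,5-dimethoxybenzaldehyde
Conditions: NBS (1.0 equiv), i-Pr2NH (cat.), CH2Cl2, 0 °C
Reagents that add atoms: N-bromosuccinimide, O=C1CCC(=O)N1Br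
Why: Phenol-directed electrophilic aromatic bromination, in which the amine/NBS couple delivers bromine ortho to the free OH, C4 is blocked, and C2 is also para to the C5 methoxy group and less crowded than C6, in line with the known 2-bromination of isovanillin.

Step 2
Reactants: 2 2-bromo-3-hydroxy-4,5-dimethoxybenzaldehyde
Product: 3 3-(benzyloxy)-2-bromo-4,5-dimethoxybenzaldehyde
Conditions: BnBr, K2CO3, DMF, rt
Reagents that add atoms: benzyl bromide, BrCc1ccccc1
Why: Williamson ether synthesis on the only phenol, which marks the future O6 with a group that can be removed at the end without acid or base.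

Step 3
Reactants: 3 3-(benzyloxy)-2-bromo-4,5-dimethoxybenzaldehyde (two molecules)
Product: 4 6,6'-bis(benzyloxy)-4,4',5,5'-tetramethoxy-[1,1'-biphenyl]-2,2'-dicarbaldehyde (racemic axis)
Conditions: Cu powder (activated), DMF, 150 °C
Reagents that add atoms: none
Why: Ullmann homocoupling of an aryl bromide activated by its ortho-formyl group, a reaction type well used for 2-bromo-3,4,5-trialkoxybenzaldehydes and tolerant of aldehydes and benzyl ethers, which forms the tetra-ortho-substituted C7–C7' bond as a racemate.

Step 4
Reactants: 4 6,6'-bis(benzyloxy)-4,4',5,5'-tetramethoxy-[1,1'-biphenyl]-2,2'-dicarbaldehyde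
Product: 6 6,6'-bis(benzyloxy)-4,4',5,5'-tetramethoxy-[1,1'-biphenyl]-2,2'-diol (racemic axis), via bis-formate 5 (not isolated)
Conditions: mCPBA, CH2Cl2, 0 °C to rt; then K2CO3 (cat.), MeOH, rt
Reagents that add atoms: 3-chloroperoxybenzoic acid, O=C(OO)c1cccc(Cl)c1
Why: Baeyer–Villiger (Dakin-type) oxidation in which the electron-rich aryl group, para to a methoxy group, migrates in preference to hydrogen, after which mild methanolysis cleaves the aryl formates and leaves the benzyl and methyl ethers alone.

Step 5
Reactants: 6 6,6'-bis(benzyloxy)-4,4',5,5'-tetramethoxy-[1,1'-biphenyl]-2,2'-diol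
Product: 8 6,6'-bis(benzyloxy)-2,2'-dihydroxy-4,4',5,5'-tetramethoxy-[1,1'-biphenyl]-3,3'-dicarbaldehyde (racemic axis), via bis-hydroxymethyl biphenol 7 (not isolated)
Conditions: MgCl2, Et3N, (CH2O)n, MeCN, reflux; aq HCl work-up
Reagents that add atoms: paraformaldehyde (reacts as formaldehyde), C=O
Why: Casnati–Skattebøl ortho-formylation, in which the magnesium phenoxide delivers formaldehyde to the only free ring position, which lies ortho to the phenol, and a second formaldehyde takes up hydride from the benzylic alkoxide to give the aldehyde.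

Step 6
Reactants: 8 6,6'-bis(benzyloxy)-2,2'-dihydroxy-4,4',5,5'-tetramethoxy-[1,1'-biphenyl]-3,3'-dicarbaldehyde
Product: 9 6,6'-bis(benzyloxy)-3,3'-diformyl-4,4',5,5'-tetramethoxy-[1,1'-biphenyl]-2,2'-diyl diacetate (racemic axis)
Conditions: Ac2O, pyridine, 4-(dimethylamino)pyridine (cat.), CH2Cl2, 0 °C to rt
Reagents that add atoms: acetic anhydride, CC(=O)OC(C)=O
Why: Nucleophile-catalysed O-acetylation of the chelated phenols, in which the acetyl group is not a protecting group but supplies C2, its methyl group and the oxygen of the future C2 hydroxyl.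

Step 7
Reactants: 9 6,6'-bis(benzyloxy)-3,3'-diformyl-4,4',5,5'-tetramethoxy-[1,1'-biphenyl]-2,2'-diyl diacetate
Product: 11 (2R,2'R)-6,6'-bis(benzyloxy)-2,2'-dihydroxy-4,4',5,5'-tetramethoxy-2,2'-dimethyl-[7,7'-bi-1-benzofuran]-3,3'(2H,2'H)-dione (single atropisomer after chromatography), via monocyclised acetoxy-aldehyde 10 (not isolated)
Conditions: (5aR,10bS)-2-(pentafluorophenyl)-5a,10b-dihydro-4H,6H-indeno[2,1-b][1,2,4]triazolo[4,3-d][1,4]oxazin-2-ium tetrafluoroborate (20 mol %), i-Pr2NEt (20 mol %), 4 Å molecular sieves, toluene, 23 °C; SiO2 chromatography (separation of the two atropisomers)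
Reagents that add atoms: none
Why: Proposed new method: the carbene adds to the C3 aldehyde and a proton shift gives the enaminol (acyl anion equivalent), whose carbon attacks the carbonyl carbon of the neighbouring aryl acetate while the enaminol O–H proton passes to the developing oxyanion, and loss of the carbene from C3 leaves the C3 ketone beside the C2 hemiketal, the tetrahedral intermediate being kept because its leaving group O1 is held in the new five-membered ring. The closest known reaction types are the enantioselective intramolecular crossed aldehyde–ketone benzoin cyclisation with chiral triazolium salts, the carbene-catalysed intramolecular Stetter route to 2,2-disubstituted benzofuran-3(2H)-ones, and the cyanide- or carbene-induced cleavage of 1,2-diketones by alcohols to aldehyde plus ester, which is the microscopic reverse and shows that the pathway exists. Each furanone ring closes by a 5-exo-trig attack that forms C2–C3, first in 9 to give 10 and then in 10 to give 11, so that the second closure completes the skeleton. C2 and C2' are each set by the catalyst, whose indane wall shields one face of the enaminol while the O–H···O=C hydrogen bond fixes which face of the acetate carbonyl is presented; the sense is assigned by analogy with ketone acceptors (the antipodal salt is equally available), the remote axis has no say, and the double reaction raises the enantiomeric purity of the (2R,2'R) product at the cost of separable (2R,2'S) isomers. The step needs the acyl anion to choose the ester over a second aldehyde and needs the equilibrium to lie on the product side: both ortho positions of each aldehyde are substituted, which blocks homo-benzoin coupling, only the C7a acetate is within reach, and the weak resonance of an aryl ester, the ring closure, the new O1-to-C3 push–pull conjugation and the relief of crowding around the hexasubstituted rings should tip the balance. The catalytic weak base and the aprotic solvent are chosen to keep the hemiketal from opening to the diketone, which would scramble C2.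

Step 8
Reactants: 11 (2R,2'R)-6,6'-bis(benzyloxy)-2,2'-dihydroxy-4,4',5,5'-tetramethoxy-2,2'-dimethyl-[7,7'-bi-1-benzofuran]-3,3'(2H,2'H)-dione
Product: 12 (2R,2'R)-2,2',6,6'-tetrahydroxy-4,4',5,5'-tetramethoxy-2,2'-dimethyl-[7,7'-bi-1-benzofuran]-3,3'(2H,2'H)-dione (CNP0171547.1)
Conditions: H2 (1 atm), 10 % Pd/C, EtOAc, rt
Reagents that add atoms: none
Why: Heterogeneous hydrogenolysis of the two aryl benzyl ethers under neutral aprotic conditions, which spares the electron-rich C3 aryl ketones and the tertiary hemiketals and offers no acid or base to open the hemiketals, so that C2 and C2' should keep their configuration.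

Compound list
1 | 3-hydroxy-4,5-dimethoxybenzaldehyde | COc1cc(C=O)cc(O)c1OC | starting material
2 | 2-bromo-3-hydroxy-4,5-dimethoxybenzaldehyde | COc1cc(C=O)c(Br)c(O)c1OC | intermediate
3 | 3-(benzyloxy)-2-bromo-4,5-dimethoxybenzaldehyde | COc1cc(C=O)c(Br)c(OCc2ccccc2)c1OC | intermediate
4 | 6,6'-bis(benzyloxy)-4,4',5,5'-tetramethoxy-[1,1'-biphenyl]-2,2'-dicarbaldehyde (racemic axis) | COc1cc(C=O)c(c(OCc2ccccc2)c1OC)-c1c(C=O)cc(OC)c(OC)c1OCc1ccccc1 | intermediate
5 | 6,6'-bis(benzyloxy)-4,4',5,5'-tetramethoxy-[1,1'-biphenyl]-2,2'-diyl diformate (not isolated) | COc1cc(OC=O)c(c(OCc2ccccc2)c1OC)-c1c(OC=O)cc(OC)c(OC)c1OCc1ccccc1 | intermediate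
6 | 6,6'-bis(benzyloxy)-4,4',5,5'-tetramethoxy-[1,1'-biphenyl]-2,2'-diol (racemic axis) | COc1cc(O)c(c(OCc2ccccc2)c1OC)-c1c(O)cc(OC)c(OC)c1OCc1ccccc1 | intermediate
7 | 6,6'-bis(benzyloxy)-3,3'-bis(hydroxymethyl)-4,4',5,5'-tetramethoxy-[1,1'-biphenyl]-2,2'-diol (not isolated) | COc1c(CO)c(O)c(c(OCc2ccccc2)c1OC)-c1c(O)c(CO)c(OC)c(OC)c1OCc1ccccc1 | intermediate
8 | 6,6'-bis(benzyloxy)-2,2'-dihydroxy-4,4',5,5'-tetramethoxy-[1,1'-biphenyl]-3,3'-dicarbaldehyde (racemic axis) | COc1c(C=O)c(O)c(c(OCc2ccccc2)c1OC)-c1c(O)c(C=O)c(OC)c(OC)c1OCc1ccccc1 | intermediate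
9 | 6,6'-bis(benzyloxy)-3,3'-diformyl-4,4',5,5'-tetramethoxy-[1,1'-biphenyl]-2,2'-diyl diacetate (racemic axis) | COc1c(C=O)c(OC(C)=O)c(c(OCc2ccccc2)c1OC)-c1c(OC(C)=O)c(C=O)c(OC)c(OC)c1OCc1ccccc1 | intermediate
10 | 3-(benzyloxy)-2-[(2R)-6-(benzyloxy)-2-hydroxy-4,5-dimethoxy-2-methyl-3-oxo-2,3-dihydro-1-benzofuran-7-yl]-6-formyl-4,5-dimethoxyphenyl acetate (not isolated) | COc1c(OCc4ccccc4)c(-c2c(OCc5ccccc5)c(OC)c(OC)c(C=O)c2OC(C)=O)c2c(c1OC)C(=O)[C@](C)(O)O2 | intermediate
11 | (2R,2'R)-6,6'-bis(benzyloxy)-2,2'-dihydroxy-4,4',5,5'-tetramethoxy-2,2'-dimethyl-[7,7'-bi-1-benzofuran]-3,3'(2H,2'H)-dione (single atropisomer) | COc1c(OCc4ccccc4)c(-c2c(OCc5ccccc5)c(OC)c(OC)c3c2O[C@@](C)(O)C3=O)c2c(c1OC)C(=O)[C@](C)(O)O2 | intermediate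
12 | (2R,2'R)-2,2',6,6'-tetrahydroxy-4,4',5,5'-tetramethoxy-2,2'-dimethyl-[7,7'-bi-1-benzofuran]-3,3'(2H,2'H)-dione | COc1c(O)c(-c2c(O)c(OC)c(OC)c3c2O[C@@](C)(O)C3=O)c2c(c1OC)C(=O)[C@](C)(O)O2 | target

Total steps: 8. Longest linear sequence: 8 steps (1 to 12).

Steps most likely to fail

Step 7 (bears the label "Proposed new method:").
- What may go wrong: slow formation of the enaminol at an aldehyde flanked by two ortho substituents.
- The acetyl group may transfer to the carbene or to adventitious water, which strips the phenol.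
- The equilibrium may not lie far enough on the product side.
- The C2 configuration may erode, either by opening of the hemiketal or by reversal of the C–C bond formation while the catalyst is present.
- Fallback (known chemistry; stepwise chain extension and oxidation replace the umpolung isomerisation, and separation replaces catalyst control). It sets out from 8. Addition of EtMgBr (excess, THF, 0 °C) should give 6,6'-bis(benzyloxy)-3,3'-bis(1-hydroxypropyl)-4,4',5,5'-tetramethoxybiphenyl-2,2'-diol F1. MnO2 (CH2Cl2, rt) should give the bis(2-hydroxypropiophenone) F2. A Riley oxidation (SeO2, dioxane–H2O, 90 °C) should give the open bis(1,2-diketone) F3, which should close spontaneously to the stereorandom bis-hemiketal F4. Preparative chromatography on a chiral stationary phase then picks out the (2R,2'R) isomer, and the sequence comes back to the route at 11.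

Step 8.
- What may go wrong: epimerisation at C2 and C2' through ring–chain tautomerism during long contact with the catalyst surface, and over-reduction of the C3 carbonyl groups.
- Fallback (changed protecting-group plan, so that no reduction follows the ring closure). It sets out from 8. Hydrogenolysis at that stage (H2, 10 % Pd/C, EtOAc), where no stereocentre is at stake, should give 2,2',6,6'-tetrahydroxy-4,4',5,5'-tetramethoxybiphenyl-3,3'-dicarbaldehyde F5. Ac2O in pyridine should give the tetraacetate F6. The isomerisation of step 7, in which only the two acetates next to an aldehyde can take part, should give the 6,6'-diacetate of the target F7. Near-neutral cleavage of the two remaining aryl acetates (NH4OAc, aq MeOH, rt) comes back to the route at 12.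

Step 1.
- What may go wrong: poor positional selectivity (attack at C6, para to the phenol) and over-bromination.
- Fallback (directed ortho-metalation replaces electrophilic substitution). It sets out from 1. MOMCl and i-Pr2NEt (CH2Cl2) should give 3-(methoxymethoxy)-4,5-dimethoxybenzaldehyde F8. The aldehyde is masked in the flask as its α-amino alkoxide with lithium N,N,N'-trimethylethylenediamide. Lithiation with n-BuLi (THF, −20 °C) between the alkoxide and the chelating OMOM group, followed by a quench with BrCF2CF2Br, should give 2-bromo-3-(methoxymethoxy)-4,5-dimethoxybenzaldehyde F9. HCl in MeOH removes the acetal, and the sequence comes back to the route at 2.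

Further compounds
F1 | step 7 | 6,6'-bis(benzyloxy)-3,3'-bis(1-hydroxypropyl)-4,4',5,5'-tetramethoxy-[1,1'-biphenyl]-2,2'-diol (mixture of carbinol epimers) | CCC(O)c1c(O)c(c(OCc2ccccc2)c(OC)c1OC)-c1c(O)c(C(O)CC)c(OC)c(OC)c1OCc1ccccc1
F2 | step 7 | 1,1'-[6,6'-bis(benzyloxy)-2,2'-dihydroxy-4,4',5,5'-tetramethoxy-[1,1'-biphenyl]-3,3'-diyl]di(propan-1-one) | CCC(=O)c1c(O)c(c(OCc2ccccc2)c(OC)c1OC)-c1c(O)c(C(=O)CC)c(OC)c(OC)c1OCc1ccccc1
F3 | step 7 | 1,1'-[6,6'-bis(benzyloxy)-2,2'-dihydroxy-4,4',5,5'-tetramethoxy-[1,1'-biphenyl]-3,3'-diyl]di(propane-1,2-dione) (open tautomer) | CC(=O)C(=O)c1c(O)c(c(OCc2ccccc2)c(OC)c1OC)-c1c(O)c(C(=O)C(C)=O)c(OC)c(OC)c1OCc1ccccc1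
F4 | step 7 | 6,6'-bis(benzyloxy)-2,2'-dihydroxy-4,4',5,5'-tetramethoxy-2,2'-dimethyl-[7,7'-bi-1-benzofuran]-3,3'(2H,2'H)-dione (no control at C2 and C2') | COc1c(OCc4ccccc4)c(-c2c(OCc5ccccc5)c(OC)c(OC)c3c2OC(C)(O)C3=O)c2c(c1OC)C(=O)C(C)(O)O2
F5 | step 8 | 2,2',6,6'-tetrahydroxy-4,4',5,5'-tetramethoxy-[1,1'-biphenyl]-3,3'-dicarbaldehyde | COc1c(C=O)c(O)c(c(O)c1OC)-c1c(O)c(C=O)c(OC)c(OC)c1O
F6 | step 8 | 3,3'-diformyl-4,4',5,5'-tetramethoxy-[1,1'-biphenyl]-2,2',6,6'-tetrayl tetraacetate | COc1c(C=O)c(OC(C)=O)c(c(OC(C)=O)c1OC)-c1c(OC(C)=O)c(C=O)c(OC)c(OC)c1OC(C)=O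
F7 | step 8 | (2R,2'R)-2,2'-dihydroxy-4,4',5,5'-tetramethoxy-2,2'-dimethyl-3,3'-dioxo-2,2',3,3'-tetrahydro-[7,7'-bi-1-benzofuran]-6,6'-diyl diacetate | COc1c(OC(C)=O)c(-c2c(OC(C)=O)c(OC)c(OC)c3c2O[C@@](C)(O)C3=O)c2c(c1OC)C(=O)[C@](C)(O)O2
F8 | step 1 | 3-(methoxymethoxy)-4,5-dimethoxybenzaldehyde | COCOc1cc(C=O)cc(OC)c1OC
F9 | step 1 | 2-bromo-3-(methoxymethoxy)-4,5-dimethoxybenzaldehyde | COCOc1c(Br)c(C=O)cc(OC)c1OC
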